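**Strategy.** The route rests on a [3+3] disconnection of ring A that at the same time opens ring B: C5–C10 and C2–C3 (labdane numbering) are cut, so that both rings arise from the acyclic triketo enal ester 7. The key step exploits the fact that C10 and C2 are the β- and carbonyl carbons of one enal unit (C10=C1–C2=O) and that C5 and C3 are the α- and γ-carbons of one dienolate (C6 ketone, C4 methylidene ester). A catalytic asymmetric intramolecular Michael addition (ring B, quaternary C10) followed in the same flask by a vinylogous aldol addition (ring A, C2 carbinol) delivers the bicyclic core; C4, C5 and C6 are then set from C10.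

Key step: step 5

Remark on numbering: labdane numbering is used (C1–C10 decalin, C17 on C8, C18 α and C19 β on C4, C20 on C10, C11–C16 side chain); α/β refer to the usual drawing with C20 β.
Remark on C8: the centre that becomes C8 is carried as an inconsequential mixture of epimers (compounds 3 and 5–11) until it becomes sp2 in step 8, and its SMILES carries no descriptor.
Assumption on step 5: the quinine-derived thiourea is assumed to expose the enal face that leads to (10S); should the sense be the opposite, the pseudo-enantiomeric quinidine-derived thiourea is used.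

**Route**

Step 1
Reactants: 1 3-methylfuran; 2 (E)-but-2-enal
Product: 3 3-(3-methylfuran-2-yl)butanal (racemic)
Conditions: (±)-5-benzyl-2,2,3-trimethylimidazolidin-4-one hydrochloride (10 mol %), THF–H2O, 0 °C, 1 in excess (3 equiv)
Reagents that add atoms: none
Why: Iminium-catalysed Friedel–Crafts-type conjugate addition of the electron-rich furan to the enal should occur at C2 of 1, the α-position that is additionally activated by the 3-methyl group, and the new stereocentre (later C8) is formed racemic because it is erased in step 8.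

Step 2
Reactants: 3 3-(3-methylfuran-2-yl)butanal; 4 methyl 2-(bromomethyl)prop-2-enoate
Product: 5 methyl 4-hydroxy-6-(3-methylfuran-2-yl)-2-methylideneheptanoate (diastereomer mixture)
Conditions: In powder, THF–H2O (1:1), 23 °C
Reagents that add atoms: none
Why: The indium-mediated Barbier allylation of the aldehyde with the 2-(methoxycarbonyl)allyl bromide runs in neutral aqueous THF, which spares the furan and leaves the product as the open hydroxy ester; the carbinol centre is unselective and is removed in step 3.

Step 3
Reactants: 5 methyl 4-hydroxy-6-(3-methylfuran-2-yl)-2-methylideneheptanoate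
Product: 6 methyl 6-(3-methylfuran-2-yl)-2-methylidene-4-oxoheptanoate
Conditions: Dess–Martin periodinane, CH2Cl2, 0 → 23 °C
Reagents that add atoms: none
Why: Dess–Martin oxidation converts the secondary alcohol into the ketone under mild conditions, so that the exocyclic double bond should stay out of conjugation and C5 becomes the doubly activated methylene needed in step 5.

Step 4
Reactants: 6 methyl 6-(3-methylfuran-2-yl)-2-methylidene-4-oxoheptanoate
Product: 7 methyl (8E)-6,8-dimethyl-2-methylidene-4,7,10-trioxodec-8-enoate
Conditions: NBS, NaHCO3, acetone–H2O (10:1), −20 °C; then pyridine, 23 °C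
Reagents that add atoms: water O
Why: Oxidative ring opening of the 2-alkylfuran with a free 5-position by NBS in aqueous acetone (bromination, hydration and loss of HBr) unmasks the 4-oxo-2-enal, the electron-poor acrylate being inert, and pyridine isomerises the first-formed (Z)-alkene to the (E)-isomer.

Step 5
Reactants: 7 methyl (8E)-6,8-dimethyl-2-methylidene-4,7,10-trioxodec-8-enoate
Product: 9 methyl (3R,4aS)-3-hydroxy-4a,6-dimethyl-5,8-dioxo-2,3,4,4a,5,6,7,8-octahydronaphthalene-1-carboxylate, via Michael adduct 8 (not isolated)
Conditions: 1-[3,5-bis(trifluoromethyl)phenyl]-3-[(8α,9S)-6′-methoxycinchonan-9-yl]thiourea (10 mol %), toluene (0.02 M), 0 → 23 °C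
Reagents that add atoms: none
Why: The quinuclidine nitrogen of the bifunctional catalyst deprotonates the doubly activated C5 methylene (α to the C6 ketone and allylic to the acrylate) while the thiourea binds the 4-oxo-enal, and the dienolate adds through its α-carbon C5 to C10, the β-carbon of the enal, in a 6-exo-trig intramolecular Michael addition that closes ring B and creates the quaternary centre; after proton transfer the still acidic C5–H of 8 is removed again and the dienolate attacks the liberated C2 aldehyde through its γ-carbon C3 in a six-membered vinylogous aldol addition that closes ring A. The closest known reaction type is the Robinson-type Michael/aldol [3+3] annulation of a ketone with an enal, run as an amine–thiourea catalysed domino reaction with an allyl ketone as pronucleophile. Regiochemistry is secured by ring size: α-attack on C10 gives a six-membered ring where γ-attack would give an eight-membered one, γ-attack on C2 gives a six-membered ring where α-attack would give a four-membered one, and 1,2-attack of C5 on C2 would need an eight-membered ring. The other acidic sites (C7, C8) are several pK units weaker, and the five-membered aldol of C5 onto the C9 ketone is reversible, so it should drain into the Michael pathway. C10 is set by the catalyst, which exposes one face of the trisubstituted enal to the tethered dienolate, and C2 is set under thermodynamic control because the reversible vinylogous aldol places the hydroxyl equatorial, trans to the axial C10 methyl. The selectivity the step needs is enantiofacial discrimination at C10, which rests on the catalyst alone since 7 carries no controlling stereocentre.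

Step 6
Reactants: 9 methyl (3R,4aS)-3-hydroxy-4a,6-dimethyl-5,8-dioxo-2,3,4,4a,5,6,7,8-octahydronaphthalene-1-carboxylate
Product: 10 methyl 6,9-dioxo-2α-(triethylsilyloxy)-11,12,13,14,15,16,18-heptanorlabd-4-en-19-oate
Conditions: TESCl, imidazole, CH2Cl2, 0 °C
Reagents that add atoms: chlorotriethylsilane CC[Si](CC)(CC)Cl
Why: Standard silylation of the only hydroxyl group protects the C2 carbinol against the organometallic and basic steps that follow.

Step 7
Reactants: 10 methyl 6,9-dioxo-2α-(triethylsilyloxy)-11,12,13,14,15,16,18-heptanorlabd-4-en-19-oate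
Product: 11 methyl 9-oxo-2α-(triethylsilyloxy)-6-(trimethylsilyloxy)-11,12,13,14,15,16-hexanorlabd-5-en-19-oate
Conditions: Me2CuLi (from MeLi and CuI), TMSCl, THF, −78 → −40 °C; Et3N, then aq. NaHCO3
Reagents that add atoms: lithium dimethylcuprate [Li+].C[Cu-]C; chlorotrimethylsilane C[Si](C)(C)Cl
Why: TMSCl-accelerated conjugate addition of the Gilman cuprate to the ene-keto ester should occur β to the more activating ketone, i.e. at C4, from the α-face anti to the axial C10 methyl, so that the new methyl group is α (C18) and the ester is β-axial (C19), and the regiodefined C6 enolate is trapped as its silyl enol ether, which masks this ketone in step 8.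

Step 8
Reactants: 11 methyl 9-oxo-2α-(triethylsilyloxy)-6-(trimethylsilyloxy)-11,12,13,14,15,16-hexanorlabd-5-en-19-oate
Product: 12 methyl 2α-(triethylsilyloxy)-9-(trifluoromethanesulfonyloxy)-6-(trimethylsilyloxy)-11,12,13,14,15,16-hexanorlabda-5,8-dien-19-oate
Conditions: KN(SiMe3)2, THF, −78 → 0 °C; then PhNTf2, −78 → 0 °C
Reagents that add atoms: N-phenylbis(trifluoromethanesulfonimide) O=S(=O)(N(c1ccccc1)S(=O)(=O)C(F)(F)F)C(F)(F)F
Why: C9 is now the only free ketone and C8 its only enolisable position, so deprotonation and O-triflation (enol triflate formation) are regiospecific and give the tetrasubstituted enol triflate, in which the stray C8 stereocentre has become sp2.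

Step 9
Reactants: 13 furan-3-carbaldehyde
Product: 14 3-ethenylfuran
Conditions: Ph3PCH3Br, KOt-Bu, Et2O, 0 → 23 °C; co-distilled and used as a solution
Reagents that add atoms: methyltriphenylphosphonium bromide C[P+](c1ccccc1)(c1ccccc1)c1ccccc1.[Br-]
Why: Wittig methylenation of the aldehyde gives the volatile vinylfuran that carries C11–C16.

Step 10
Reactants: 12 methyl 2α-(triethylsilyloxy)-9-(trifluoromethanesulfonyloxy)-6-(trimethylsilyloxy)-11,12,13,14,15,16-hexanorlabda-5,8-dien-19-oate; 14 3-ethenylfuran
Product: 17 methyl 15,16-epoxy-6-oxo-2α-(triethylsilyloxy)labda-8,13(16),14-trien-19-oate, via alkylborane 15 (not isolated), via coupled silyl enol ether 16 (not isolated)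
Conditions: 14, 9-BBN-H, THF, 23 °C; then 12, Pd(dppf)Cl2 (5 mol %), AsPh3, K3PO4, DMF, 50 °C; then 0.5 M aq. citric acid, THF, 0 °C
Reagents that add atoms: none
Why: Anti-Markovnikov hydroboration of the vinyl group and B-alkyl Suzuki–Miyaura coupling of the borane with the enol triflate form the C9–C11 bond without moving the tetrasubstituted double bond, and the mild acidic hydrolysis of the silyl enol ether protonates C5 from the open α-face (the β-face is blocked by C20 and the axial ester), which gives the trans ring fusion that is also the thermodynamic one.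

Step 11
Reactants: 17 methyl 15,16-epoxy-6-oxo-2α-(triethylsilyloxy)labda-8,13(16),14-trien-19-oate
Product: 18 15,16-epoxy-2α-(triethylsilyloxy)labda-8,13(16),14-triene-6α,19-diol
Conditions: Li, NH3(l), THF, EtOH, −78 → −33 °C; NH4Cl
Reagents that add atoms: none
Why: Dissolving-metal reduction should give the equatorial 6α-alcohol because the carbinyl anion is protonated under thermodynamic control (hydride reagents would attack from the α-face and give the axial 6β-alcohol), and it reduces the axial methyl ester to the C19 alcohol at the same time (Bouveault–Blanc type), while the tetrasubstituted alkene, the 3-alkylfuran and the silyl ether should be inert.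

Step 12
Reactants: 18 15,16-epoxy-2α-(triethylsilyloxy)labda-8,13(16),14-triene-6α,19-diol
Product: 19 15,16-epoxy-2α,19-bis(triethylsilyloxy)labda-8,13(16),14-trien-6α-ol
Conditions: TESCl (1.05 equiv), imidazole, CH2Cl2, −20 °C
Reagents that add atoms: chlorotriethylsilane CC[Si](CC)(CC)Cl
Why: Silylation with a slight excess of TESCl at low temperature discriminates the primary C19 hydroxyl from the hindered secondary 6α-hydroxyl.

Step 13
Reactants: 19 15,16-epoxy-2α,19-bis(triethylsilyloxy)labda-8,13(16),14-trien-6α-ol
Product: 20 6α-acetoxy-15,16-epoxy-2α,19-bis(triethylsilyloxy)labda-8,13(16),14-triene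
Conditions: Ac2O, 4-(dimethylamino)pyridine, pyridine, 40 °C
Reagents that add atoms: acetic anhydride CC(=O)OC(C)=O
Why: DMAP-catalysed acyl transfer acetylates the remaining hindered secondary alcohol.

Step 14
Reactants: 20 6α-acetoxy-15,16-epoxy-2α,19-bis(triethylsilyloxy)labda-8,13(16),14-triene
Product: 21 6α-acetoxy-16-hydroxy-2α,19-bis(triethylsilyloxy)labda-8,13-dien-15,16-olide (C16 epimers)
Conditions: O2, visible light, 5,10,15,20-tetraphenylporphyrin (1 mol %), i-Pr2NEt, CH2Cl2, −78 °C
Reagents that add atoms: dioxygen O=O
Why: [4+2] Cycloaddition of singlet oxygen to the 3-alkylfuran, which should be faster than the ene reaction of the hindered tetrasubstituted alkene, gives an endoperoxide from which the hindered base removes the more accessible H15 (Kornblum–DeLaMare-type fragmentation), so that the carbonyl ends at C15 and the lactol at C16; the C16 epimer mixture is removed in step 15.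

Step 15
Reactants: 21 6α-acetoxy-16-hydroxy-2α,19-bis(triethylsilyloxy)labda-8,13-dien-15,16-olide
Product: 23 6α-acetoxy-2α,19-dihydroxylabda-8,13-dien-15,16-olide (CNP0231903.1), via bis-silylated butenolide 22 (not isolated)
Conditions: NaBH4, EtOH, 0 °C; then 1 M aq. HCl, THF, 23 °C
Reagents that add atoms: none
Why: Borohydride reduces the open-chain aldehyde tautomer of the γ-hydroxybutenolide, and acidification closes the butenolide and hydrolyses both triethylsilyl ethers, conditions under which the hindered acetate and the tetrasubstituted alkene should survive.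

**Compound list**

1 | 3-methylfuran | Cc1ccoc1 | starting material
2 | (E)-but-2-enal | C/C=C/C=O | starting material
3 | 3-(3-methylfuran-2-yl)butanal (racemic) | O=CCC(C)c1occc1C | intermediate
4 | methyl 2-(bromomethyl)prop-2-enoate | COC(=O)C(=C)CBr | starting material
5 | methyl 4-hydroxy-6-(3-methylfuran-2-yl)-2-methylideneheptanoate (diastereomers) | COC(=O)C(=C)CC(O)CC(C)c1occc1C | intermediate
6 | methyl 6-(3-methylfuran-2-yl)-2-methylidene-4-oxoheptanoate | COC(=O)C(=C)CC(=O)CC(C)c1occc1C | intermediate
7 | methyl (8E)-6,8-dimethyl-2-methylidene-4,7,10-trioxodec-8-enoate | COC(=O)C(=C)CC(=O)CC(C)C(=O)/C(C)=C/C=O | intermediate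
8 | methyl 2-[2,4-dimethyl-3,6-dioxo-2-(2-oxoethyl)cyclohexyl]prop-2-enoate (Michael adduct, C10 as in 9) | O=C1CC(C)C(=O)[C@@](C)(CC=O)C1C(=C)C(=O)OC | intermediate (not isolated)
9 | methyl (3R,4aS)-3-hydroxy-4a,6-dimethyl-5,8-dioxo-2,3,4,4a,5,6,7,8-octahydronaphthalene-1-carboxylate (2α-OH, 10β-Me in labdane terms) | O=C1CC(C)C(=O)[C@@]2(C)C[C@@H](O)CC(C(=O)OC)=C12 | intermediate
10 | methyl 6,9-dioxo-2α-(triethylsilyloxy)-11,12,13,14,15,16,18-heptanorlabd-4-en-19-oate | O=C1CC(C)C(=O)[C@@]2(C)C[C@@H](O[Si](CC)(CC)CC)CC(C(=O)OC)=C12 | intermediate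
11 | methyl 9-oxo-2α-(triethylsilyloxy)-6-(trimethylsilyloxy)-11,12,13,14,15,16-hexanorlabd-5-en-19-oate | C[Si](C)(C)OC=1CC(C)C(=O)[C@@]2(C)C[C@@H](O[Si](CC)(CC)CC)C[C@](C)(C(=O)OC)C2=1 | intermediate
12 | methyl 2α-(triethylsilyloxy)-9-(trifluoromethanesulfonyloxy)-6-(trimethylsilyloxy)-11,12,13,14,15,16-hexanorlabda-5,8-dien-19-oate | C[Si](C)(C)OC=1CC(C)=C(OS(=O)(=O)C(F)(F)F)[C@@]2(C)C[C@@H](O[Si](CC)(CC)CC)C[C@](C)(C(=O)OC)C2=1 | intermediate
13 | furan-3-carbaldehyde | O=Cc1ccoc1 | starting material
14 | 3-ethenylfuran | C=Cc1ccoc1 | intermediate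
15 | 9-[2-(furan-3-yl)ethyl]-9-borabicyclo[3.3.1]nonane | c1cc(CCB2C3CCCC2CCC3)co1 | intermediate (not isolated)
16 | methyl 15,16-epoxy-2α-(triethylsilyloxy)-6-(trimethylsilyloxy)labda-5,8,13(16),14-tetraen-19-oate | C[Si](C)(C)OC=1CC(C)=C(CCc3ccoc3)[C@@]2(C)C[C@@H](O[Si](CC)(CC)CC)C[C@](C)(C(=O)OC)C2=1 | intermediate (not isolated)
17 | methyl 15,16-epoxy-6-oxo-2α-(triethylsilyloxy)labda-8,13(16),14-trien-19-oate (5α-H) | O=C1CC(C)=C(CCc3ccoc3)[C@@]2(C)C[C@@H](O[Si](CC)(CC)CC)C[C@](C)(C(=O)OC)[C@H]12 | intermediate
18 | 15,16-epoxy-2α-(triethylsilyloxy)labda-8,13(16),14-triene-6α,19-diol | O[C@H]1CC(C)=C(CCc3ccoc3)[C@@]2(C)C[C@@H](O[Si](CC)(CC)CC)C[C@](C)(CO)[C@H]12 | intermediate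
19 | 15,16-epoxy-2α,19-bis(triethylsilyloxy)labda-8,13(16),14-trien-6α-ol | O[C@H]1CC(C)=C(CCc3ccoc3)[C@@]2(C)C[C@@H](O[Si](CC)(CC)CC)C[C@](C)(CO[Si](CC)(CC)CC)[C@H]12 | intermediate
20 | 6α-acetoxy-15,16-epoxy-2α,19-bis(triethylsilyloxy)labda-8,13(16),14-triene | CC(=O)O[C@H]1CC(C)=C(CCc3ccoc3)[C@@]2(C)C[C@@H](O[Si](CC)(CC)CC)C[C@](C)(CO[Si](CC)(CC)CC)[C@H]12 | intermediate
21 | 6α-acetoxy-16-hydroxy-2α,19-bis(triethylsilyloxy)labda-8,13-dien-15,16-olide (C16 epimers) | CC(=O)O[C@H]1CC(C)=C(CCC3=CC(=O)OC3O)[C@@]2(C)C[C@@H](O[Si](CC)(CC)CC)C[C@](C)(CO[Si](CC)(CC)CC)[C@H]12 | intermediate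
22 | 6α-acetoxy-2α,19-bis(triethylsilyloxy)labda-8,13-dien-15,16-olide | CC(=O)O[C@H]1CC(C)=C(CCC3=CC(=O)OC3)[C@@]2(C)C[C@@H](O[Si](CC)(CC)CC)C[C@](C)(CO[Si](CC)(CC)CC)[C@H]12 | intermediate (not isolated)
23 | 6α-acetoxy-2α,19-dihydroxylabda-8,13-dien-15,16-olide (CNP0231903.1) | CC(=O)O[C@H]1CC(C)=C(CCC2=CC(=O)OC2)[C@@]2(C)C[C@@H](O)C[C@](C)(CO)[C@H]12 | target

**Step count.** Total: 15 steps. Longest linear sequence: 14 steps (steps 1–8 and 10–15, from 3-methylfuran); step 9 is a one-step branch.

**The three steps most likely to fail**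

Step 5. The process at risk is insufficient enantiofacial discrimination in the Michael addition at the trisubstituted, doubly activated alkene, together with slow catalyst turnover with the acidic substrate. Fallback: from 7, the same Michael/vinylogous aldol sequence is run with an achiral amidine base (DBU, 10 mol %, toluene, 23 °C), which should give 9 as a racemate, that is, together with its mirror image methyl (3S,4aR)-3-hydroxy-4a,6-dimethyl-5,8-dioxo-2,3,4,4a,5,6,7,8-octahydronaphthalene-1-carboxylate F1. The two are separated by preparative supercritical-fluid chromatography on a chiral stationary phase, and the route is rejoined at 9.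

Step 7. The process at risk is single-electron reduction of the doubly activated tetrasubstituted alkene by the cuprate in place of methyl transfer, or attack on the wrong face of C4. Fallback: from 10, conjugate reduction with [(Ph3P)CuH]6 in the presence of TMSCl gives the silyl enol ether methyl 9-oxo-2α-(triethylsilyloxy)-6-(trimethylsilyloxy)-11,12,13,14,15,16,18-heptanorlabd-5-en-19-oate F2 (C4 and C8 epimers). KN(SiMe3)2 and PhNTf2 convert its C9 ketone, which is more acidic than the ester, into the enol triflate methyl 2α-(triethylsilyloxy)-9-(trifluoromethanesulfonyloxy)-6-(trimethylsilyloxy)-11,12,13,14,15,16,18-heptanorlabda-5,8-dien-19-oate F3. Deprotonation of the ester with LiN(i-Pr)2 (THF–DMPU, −78 °C) and C-methylation with MeI from the α-face, the classical equatorial alkylation that leaves the ester axial, rejoins the route at 12.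

Step 10. The process at risk is slow oxidative addition and transmetalation at the hindered tetrasubstituted triflate, so that protodeboronation and β-hydride elimination of the alkylpalladium intermediate win. Fallback: from 12, Stille coupling with the much smaller partner Bu3SnCH=CH2 (Pd(PPh3)4, LiCl, THF, 60 °C) gives the diene methyl 2α-(triethylsilyloxy)-6-(trimethylsilyloxy)-13,14,15,16-tetranorlabda-5,8,11-trien-19-oate F4. 9-BBN-H adds only to its terminal vinyl group and gives the alkylborane methyl 12-(9-borabicyclo[3.3.1]nonan-9-yl)-2α-(triethylsilyloxy)-6-(trimethylsilyloxy)-13,14,15,16-tetranorlabda-5,8-dien-19-oate F5. Its B-alkyl Suzuki coupling then takes place at the unhindered partner 3-bromofuran (Pd(dppf)Cl2, K3PO4, DMF) and rejoins the route at 16, which is hydrolysed to 17 as in step 10.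

**Further compounds**

F1 | step 5 | methyl (3S,4aR)-3-hydroxy-4a,6-dimethyl-5,8-dioxo-2,3,4,4a,5,6,7,8-octahydronaphthalene-1-carboxylate (ent-9) | O=C1CC(C)C(=O)[C@]2(C)C[C@H](O)CC(C(=O)OC)=C12
F2 | step 7 | methyl 9-oxo-2α-(triethylsilyloxy)-6-(trimethylsilyloxy)-11,12,13,14,15,16,18-heptanorlabd-5-en-19-oate | C[Si](C)(C)OC=1CC(C)C(=O)[C@@]2(C)C[C@@H](O[Si](CC)(CC)CC)CC(C(=O)OC)C2=1
F3 | step 7 | methyl 2α-(triethylsilyloxy)-9-(trifluoromethanesulfonyloxy)-6-(trimethylsilyloxy)-11,12,13,14,15,16,18-heptanorlabda-5,8-dien-19-oate | C[Si](C)(C)OC=1CC(C)=C(OS(=O)(=O)C(F)(F)F)[C@@]2(C)C[C@@H](O[Si](CC)(CC)CC)CC(C(=O)OC)C2=1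
F4 | step 10 | methyl 2α-(triethylsilyloxy)-6-(trimethylsilyloxy)-13,14,15,16-tetranorlabda-5,8,11-trien-19-oate | C[Si](C)(C)OC=1CC(C)=C(C=C)[C@@]2(C)C[C@@H](O[Si](CC)(CC)CC)C[C@](C)(C(=O)OC)C2=1
F5 | step 10 | methyl 12-(9-borabicyclo[3.3.1]nonan-9-yl)-2α-(triethylsilyloxy)-6-(trimethylsilyloxy)-13,14,15,16-tetranorlabda-5,8-dien-19-oate | C[Si](C)(C)OC=1CC(C)=C(CCB3C4CCCC3CCC4)[C@@]2(C)C[C@@H](O[Si](CC)(CC)CC)C[C@](C)(C(=O)OC)C2=1
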